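**Retrosynthetic overview**
1. Target ⇐ C4 chlorination of the 14‑membered 3,5‑diketo lactone.
2. 14‑membered ring ⇐ ring contraction (sulfur extrusion, forms C3–C4) of a 15‑membered thia‑lactone, closed by S‑alkylation of a C1–C3 thiomalonate (already esterified to O–C21) on a C5 chloromethyl ketone.
3. Side chain ⇐ two stereospecific 1,2‑boronate shifts on the ring C15–B bond: carbenoid homologation (C15–C16, sets C16), then Zweifel coupling (C16–C17, 17Z), then Z‑reduction of the 19‑yne.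
4. Rings A and B ⇐ formed together by a catalyst‑controlled intramolecular Diels–Alder reaction of a 1‑boryl (E,E,E)‑trienimide; C8 from (S)‑3‑bromo‑2‑methylpropan‑1‑ol, C21 from (S)‑but‑3‑yn‑2‑ol.
5. Ring order: A + B in one step, then the 15‑membered thia‑lactone, contracted to the 14‑membered macrolide.

Assumption: the drawn enol (C5–OH cis to Cl) is one tautomeric/geometric form of the 4‑chloro‑3,5‑diketone, and C2 (between the lactone and ketone carbonyls) is configurationally labile and is taken to settle in the (2S) series under equilibrating conditions.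

Locants (macrolide skeleton): C1 lactone C=O, C2 (CHMe), C3 ketone, C4 (CCl), C5 enol carbon, ring A = C6, C7, C12, C13=C14, C15, ring B = C7, C8(Me), C9–C11, C12, then C16 (CHMe), C17=C18, C19=C20, C21 (CH(Me)O). Bpin = 4,4,5,5‑tetramethyl‑1,3,2‑dioxaborolan‑2‑yl. Target descriptors: 2S,6R,7R,8R,12S,15S,16R,17Z,19Z,21S.

**Route**

Step 1
Reactants: 1 (S)-3-bromo-2-methylpropan-1-ol; 2 but-3-en-1-ylmagnesium bromide
Product: 3 (R)-2-methylhept-6-en-1-ol
Conditions: 2 (2.3 equiv), Li2CuCl4 (3 mol %), THF, −20 to 0 °C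
Reagents that add atoms: none
Why: Copper-catalysed sp3–sp3 Kochi coupling of the primary bromide with the Grignard reagent (the first equivalent only deprotonates the hydroxyl) extends the chain without touching the chiral-pool stereocentre, which becomes C8.

Step 2
Reactants: 3 (R)-2-methylhept-6-en-1-ol; 4 (E)-but-2-enal
Product: 5 (2E,7R)-8-hydroxy-7-methyloct-2-enal
Conditions: 4 (5 equiv), second-generation Hoveyda–Grubbs catalyst RuCl2(SIMes)(=CH-C6H4-2-OiPr) (2 mol %), CH2Cl2, 40 °C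
Reagents that add atoms: none
Why: Cross-metathesis of a terminal alkene with excess crotonaldehyde is a reliable E-selective route to enals and tolerates the free alcohol.

Step 3
Reactants: 5 (2E,7R)-8-hydroxy-7-methyloct-2-enal
Product: 6 (2R,6E,8E)-2-methyl-9-(Bpin)nona-6,8-dien-1-ol
Conditions: CH2(Bpin)2 (2.3 equiv), LiTMP (2.3 equiv), THF, 0 °C; then 5, −78 °C to rt
Reagents that add atoms: bis(pinacolato)borylmethane CC1(C)OB(CB2OC(C)(C)C(C)(C)O2)OC1(C)C
Why: Boron–Wittig olefination, in which 1,2-addition of the gem-diboryl carbanion to the aldehyde and syn B–O elimination give the E-alkenyl boronate and hence the (E,E)-dienyl boronate, with one extra equivalent of base covering the hydroxyl.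

Step 4
Reactants: 6 (2R,6E,8E)-2-methyl-9-(Bpin)nona-6,8-dien-1-ol
Product: 7 (2R,6E,8E)-2-methyl-9-(Bpin)nona-6,8-dienal
Conditions: Dess–Martin periodinane, CH2Cl2, 0 °C to rt
Reagents that add atoms: none
Why: Dess–Martin oxidation gives the α-branched aldehyde without base, so C8 is not epimerised and the dienyl boronate is untouched.

Step 5
Reactants: 7 (2R,6E,8E)-2-methyl-9-(Bpin)nona-6,8-dienal
Product: 8 3-[(2E,4R,8E,10E)-4-methyl-11-(Bpin)undeca-2,8,10-trienoyl]-1,3-oxazolidin-2-one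
Conditions: (EtO)2P(O)CH2C(O)-oxazolidinone, LiCl, iPr2NEt, MeCN, rt
Reagents that add atoms: diethyl [2-oxo-2-(2-oxo-1,3-oxazolidin-3-yl)ethyl]phosphonate CCOP(=O)(OCC)CC(=O)N1CCOC1=O
Why: Masamune–Roush Horner–Wadsworth–Emmons olefination is E-selective and mild enough to keep the α-stereocentre.

Step 6
Reactants: 8 3-[(2E,4R,8E,10E)-4-methyl-11-(Bpin)undeca-2,8,10-trienoyl]-1,3-oxazolidin-2-one
Product: 10 methyl (1R,2R,4aS,8R,8aR)-8-methyl-2-(Bpin)-1,2,4a,5,6,7,8,8a-octahydronaphthalene-1-carboxylate, via imide cycloadduct 9 (not isolated)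
Conditions: [Cu((S,S)-tBu-box)](SbF6)2 (10 mol %; tBu-box = 2,2'-(propane-2,2-diyl)bis[(4S)-4-tert-butyl-4,5-dihydrooxazole]), CH2Cl2, 25 °C, 48 h; then MeOH, K2CO3 (0.2 equiv), 0 °C
Reagents that add atoms: methanol CO
Why: Intramolecular Diels–Alder reaction of the two-point-bound imide in the square-planar copper bis(oxazoline) complex, where the endo mode gives the trans ring fusion and fixes C6, C7, C12 and C15 relative to each other, the ligand directs the diene to the Re face of C6 so that the C8 methyl ends up axial (cis to the C6–C7 bond) against its modest intrinsic preference, and in situ methanolysis gives an ester that survives the organolithium steps.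

Step 7
Reactants: 11 ethanol
Product: 12 ethyl N,N-diisopropylcarbamate
Conditions: iPr2NC(O)Cl, Et3N, CH2Cl2, reflux
Reagents that add atoms: N,N-diisopropylcarbamoyl chloride CC(C)N(C(C)C)C(Cl)=O
Why: Carbamoylation of ethanol gives the Hoppe carbamate needed for sparteine-mediated lithiation.

Step 8
Reactants: 10 methyl (1R,2R,4aS,8R,8aR)-8-methyl-2-(Bpin)-1,2,4a,5,6,7,8,8a-octahydronaphthalene-1-carboxylate; 12 ethyl N,N-diisopropylcarbamate
Product: 15 methyl (1R,2R,4aS,8R,8aR)-8-methyl-2-[(1S)-1-(Bpin)ethyl]-1,2,4a,5,6,7,8,8a-octahydronaphthalene-1-carboxylate, via lithiated carbamate 13 (not isolated), via boronate complex 14 (not isolated)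
Conditions: 12 (1.4 equiv), s-BuLi, (+)-sparteine, Et2O, −78 °C, 5 h; then 10, −78 °C, 1 h; then MgBr2·OEt2, 35 °C
Reagents that add atoms: none
Why: Lithiation–borylation, in which (+)-sparteine-directed deprotonation gives the configurationally stable (R)-lithiated carbamate that adds to boron with retention, and the antiperiplanar 1,2-shift of C15 from boron to carbon (inversion at the carbenoid carbon, retention at C15) forms C15–C16 and sets C16 by reagent control.

Step 9
Reactants: 16 (S)-but-3-yn-2-ol; 17 (E)-1,2-diiodoethene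
Product: 19 {[(2S,5E)-6-iodohex-5-en-3-yn-2-yl]oxy}trimethylsilane, via iodoenynol 18 (not isolated)
Conditions: 17 (5 equiv), Pd(PPh3)4 (3 mol %), CuI (6 mol %), iPr2NH, THF, 0 °C to rt; then Me3SiCl, imidazole
Reagents that add atoms: chlorotrimethylsilane C[Si](C)(C)Cl
Why: Sonogashira mono-coupling with excess diiodoethene keeps the E geometry and the chiral-pool carbinol centre (C21), and the alcohol is capped as its silyl ether in the same flask.

Step 10
Reactants: 15 methyl (1R,2R,4aS,8R,8aR)-8-methyl-2-[(1S)-1-(Bpin)ethyl]-1,2,4a,5,6,7,8,8a-octahydronaphthalene-1-carboxylate; 19 {[(2S,5E)-6-iodohex-5-en-3-yn-2-yl]oxy}trimethylsilane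
Product: 22 methyl (1R,2S,4aS,8R,8aR)-2-[(2R,3Z,7S)-7-hydroxyoct-3-en-5-yn-2-yl]-8-methyl-1,2,4a,5,6,7,8,8a-octahydronaphthalene-1-carboxylate, via alkenyllithium 20 (not isolated), via boronate complex 21 (not isolated)
Conditions: 19 (1.5 equiv), t-BuLi (3.0 equiv), Et2O, −78 °C; then 15, −78 to 0 °C; then I2, THF, −78 °C; then NaOMe, MeOH, −78 °C to rt
Reagents that add atoms: none
Why: Zweifel olefination, in which iodine–lithium exchange gives the E-alkenyllithium with retention, iodination of the boronate complex triggers the 1,2-shift of C16 from boron to carbon (retention at C16), anti elimination inverts the alkene to the 17Z-enyne, and methoxide removes the silyl ether.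

Step 11
Reactants: 22 methyl (1R,2S,4aS,8R,8aR)-2-[(2R,3Z,7S)-7-hydroxyoct-3-en-5-yn-2-yl]-8-methyl-1,2,4a,5,6,7,8,8a-octahydronaphthalene-1-carboxylate
Product: 23 methyl (1R,2S,4aS,8R,8aR)-2-[(2R,3Z,5Z,7S)-7-hydroxyocta-3,5-dien-2-yl]-8-methyl-1,2,4a,5,6,7,8,8a-octahydronaphthalene-1-carboxylate
Conditions: Zn dust activated with Cu(OAc)2 and AgNO3, MeOH/H2O 1:1, 40 °C
Reagents that add atoms: none
Why: Activated zinc reduces the conjugated, propargylic-alcohol-activated alkyne by cis delivery of hydrogen to the 19Z-alkene and leaves the isolated ring alkene and the ester alone.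

Step 12
Reactants: 23 methyl (1R,2S,4aS,8R,8aR)-2-[(2R,3Z,5Z,7S)-7-hydroxyocta-3,5-dien-2-yl]-8-methyl-1,2,4a,5,6,7,8,8a-octahydronaphthalene-1-carboxylate
Product: 24 2-chloro-1-[(1R,2S,4aS,8R,8aR)-2-[(2R,3Z,5Z,7S)-7-hydroxyocta-3,5-dien-2-yl]-8-methyl-1,2,4a,5,6,7,8,8a-octahydronaphthalen-1-yl]ethan-1-one
Conditions: ICH2Cl (2.5 equiv), MeLi·LiBr (3.3 equiv), THF, −78 °C; AcOH quench at −78 °C
Reagents that add atoms: chloroiodomethane ClCI
Why: Chloromethyllithium made in situ by iodine–lithium exchange adds once to the ester because the tetrahedral adduct survives at −78 °C (carbenoid homologation of esters to α-chloroketones), which installs C4 as an electrophile.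

Step 13
Reactants: 25 methylmalonic acid
Product: 26 2-methyl-3-oxo-3-{[2-(trimethylsilyl)ethyl]sulfanyl}propanoic acid (racemic)
Conditions: Me3SiCH2CH2SH (1.0 equiv), DCC (1.0 equiv), MeCN, 0 °C
Reagents that add atoms: 2-(trimethylsilyl)ethanethiol C[Si](C)(C)CCS
Why: Carbodiimide-mediated mono-thioesterification of a malonic acid gives the malonic acid half thioester, whose C2 centre is left racemic because it is set later under equilibration.

Step 14
Reactants: 24 2-chloro-1-[(1R,2S,4aS,8R,8aR)-2-[(2R,3Z,5Z,7S)-7-hydroxyocta-3,5-dien-2-yl]-8-methyl-1,2,4a,5,6,7,8,8a-octahydronaphthalen-1-yl]ethan-1-one; 26 2-methyl-3-oxo-3-{[2-(trimethylsilyl)ethyl]sulfanyl}propanoic acid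
Product: 27 (2S,3Z,5Z,7R)-7-[(1R,2S,4aS,8R,8aR)-1-(chloroacetyl)-8-methyl-1,2,4a,5,6,7,8,8a-octahydronaphthalen-2-yl]octa-3,5-dien-2-yl 2-methyl-3-oxo-3-{[2-(trimethylsilyl)ethyl]sulfanyl}propanoate (C2 epimers)
Conditions: 26 (1.5 equiv), DCC (1.5 equiv), CH2Cl2, −20 to 0 °C
Reagents that add atoms: none
Why: Carbodiimide coupling of the half thioester (through its ketene) acylates the secondary alcohol under neutral conditions with retention at C21 and without base that would disturb the chloroketone.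

Step 15
Reactants: 27 (2S,3Z,5Z,7R)-7-[(1R,2S,4aS,8R,8aR)-1-(chloroacetyl)-8-methyl-1,2,4a,5,6,7,8,8a-octahydronaphthalen-2-yl]octa-3,5-dien-2-yl 2-methyl-3-oxo-3-{[2-(trimethylsilyl)ethyl]sulfanyl}propanoate
Product: 30 (2S,6R,7R,8R,12S,15S,16R,17Z,19Z,21S)-4-deschloro macrolide (14-membered 3,5-diketo lactone), via thiocarboxylate 28 (not isolated), via thialactone 29 (not isolated)
Conditions: Bu4NF (1.05 equiv), THF/MeCN, 1 mM, 0 °C to rt; then PPh3 (3 equiv), LiBr (5 equiv), DBU (2 equiv), MeCN, 50 °C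
Reagents that add atoms: none
Why: Proposed new method: fluoride unmasks the thiocarboxylate, whose soft sulfur closes the 15-membered ring by SN2 on the α-chloroketone, then LiBr/DBU soft-enolises C4 toward the C5 ketone, the enolate attacks the adjacent malonyl-activated thioester carbonyl C3 (3-exo-trig) and PPh3 strips sulfur from the resulting thiirane, so that sulfur is extruded, the C3–C4 bond forms and the ring contracts from 15 to 14 atoms while C2 equilibrates under DBU to the 2S epimer; the closest known reaction is the Eschenmoser sulfide contraction of S-(2-oxoalkyl) thioesters to 1,3-diketones, which has not been shown on a macrocyclic thiomalonate.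

Step 16
Reactants: 30 (2S,6R,7R,8R,12S,15S,16R,17Z,19Z,21S)-4-deschloro macrolide
Product: 31 CNP0477386.1 (target)
Conditions: N-chlorosuccinimide (1.0 equiv), CH2Cl2, −20 °C
Reagents that add atoms: N-chlorosuccinimide O=C1CCC(=O)N1Cl
Why: Electrophilic chlorination of the enolised 1,3-diketone at its central carbon C4, the most acidic and nucleophilic position, with one equivalent of reagent gives the monochloro enol.

**Compound list**
1 | (S)-3-bromo-2-methylpropan-1-ol | OC[C@H](C)CBr | starting material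
2 | but-3-en-1-ylmagnesium bromide | C=CCC[Mg]Br | starting material
3 | (R)-2-methylhept-6-en-1-ol | OC[C@H](C)CCCC=C | intermediate
4 | (E)-but-2-enal | C/C=C/C=O | starting material
5 | (2E,7R)-8-hydroxy-7-methyloct-2-enal | OC[C@H](C)CCC/C=C/C=O | intermediate
6 | (2R,6E,8E)-2-methyl-9-(Bpin)nona-6,8-dien-1-ol | OC[C@H](C)CCC/C=C/C=C/B1OC(C)(C)C(C)(C)O1 | intermediate
7 | (2R,6E,8E)-2-methyl-9-(Bpin)nona-6,8-dienal | O=C[C@H](C)CCC/C=C/C=C/B1OC(C)(C)C(C)(C)O1 | intermediate
8 | 3-[(2E,4R,8E,10E)-4-methyl-11-(Bpin)undeca-2,8,10-trienoyl]-1,3-oxazolidin-2-one | O=C1OCCN1C(=O)/C=C/[C@H](C)CCC/C=C/C=C/B2OC(C)(C)C(C)(C)O2 | intermediate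
9 | 3-{[(1R,2R,4aS,8R,8aR)-8-methyl-2-(Bpin)-1,2,4a,5,6,7,8,8a-octahydronaphthalen-1-yl]carbonyl}-1,3-oxazolidin-2-one (imide cycloadduct) | CC1(C)C(C)(C)OB(O1)[C@@H]2C=C[C@@H]3CCC[C@@H](C)[C@H]3[C@@H]2C(=O)N4CCOC4=O | intermediate
10 | methyl (1R,2R,4aS,8R,8aR)-8-methyl-2-(Bpin)-1,2,4a,5,6,7,8,8a-octahydronaphthalene-1-carboxylate | CC1(C)C(C)(C)OB(O1)[C@@H]2C=C[C@@H]3CCC[C@@H](C)[C@H]3[C@@H]2C(=O)OC | intermediate
11 | ethanol | CCO | starting material
12 | ethyl N,N-diisopropylcarbamate | CCOC(=O)N(C(C)C)C(C)C | intermediate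
13 | (R)-1-lithioethyl N,N-diisopropylcarbamate (sparteine-bound lithiated carbamate) | C[C@@H]([Li])OC(=O)N(C(C)C)C(C)C | intermediate
14 | lithium boronate (ate) complex from 10 and 13 | [Li+].CC1(C)C(C)(C)O[B-](O1)([C@H](C)OC(=O)N(C(C)C)C(C)C)[C@@H]2C=C[C@@H]3CCC[C@@H](C)[C@H]3[C@@H]2C(=O)OC | intermediate
15 | methyl (1R,2R,4aS,8R,8aR)-8-methyl-2-[(1S)-1-(Bpin)ethyl]-1,2,4a,5,6,7,8,8a-octahydronaphthalene-1-carboxylate | CC1(C)C(C)(C)OB(O1)[C@@H](C)[C@@H]2C=C[C@@H]3CCC[C@@H](C)[C@H]3[C@@H]2C(=O)OC | intermediate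
16 | (S)-but-3-yn-2-ol | C[C@H](O)C#C | starting material
17 | (E)-1,2-diiodoethene | I/C=C/I | starting material
18 | (2S,5E)-6-iodohex-5-en-3-yn-2-ol (iodoenynol) | C[C@H](O)C#C/C=C/I | intermediate
19 | {[(2S,5E)-6-iodohex-5-en-3-yn-2-yl]oxy}trimethylsilane | C[C@H](O[Si](C)(C)C)C#C/C=C/I | intermediate
20 | (1E,5S)-1-lithio-5-(trimethylsilyloxy)hex-1-en-3-yne (alkenyllithium) | C[C@H](O[Si](C)(C)C)C#C/C=C/[Li] | intermediate
21 | lithium alkenylboronate (ate) complex from 15 and 20 | [Li+].C[C@H](O[Si](C)(C)C)C#C/C=C/[B-]1(OC(C)(C)C(C)(C)O1)[C@@H](C)[C@@H]2C=C[C@@H]3CCC[C@@H](C)[C@H]3[C@@H]2C(=O)OC | intermediate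
22 | methyl (1R,2S,4aS,8R,8aR)-2-[(2R,3Z,7S)-7-hydroxyoct-3-en-5-yn-2-yl]-8-methyl-1,2,4a,5,6,7,8,8a-octahydronaphthalene-1-carboxylate | C[C@H](O)C#C/C=C\[C@@H](C)[C@@H]2C=C[C@@H]3CCC[C@@H](C)[C@H]3[C@@H]2C(=O)OC | intermediate
23 | methyl (1R,2S,4aS,8R,8aR)-2-[(2R,3Z,5Z,7S)-7-hydroxyocta-3,5-dien-2-yl]-8-methyl-1,2,4a,5,6,7,8,8a-octahydronaphthalene-1-carboxylate | C[C@H](O)/C=C\C=C/[C@@H](C)[C@@H]2C=C[C@@H]3CCC[C@@H](C)[C@H]3[C@@H]2C(=O)OC | intermediate
24 | 2-chloro-1-[(1R,2S,4aS,8R,8aR)-2-[(2R,3Z,5Z,7S)-7-hydroxyocta-3,5-dien-2-yl]-8-methyl-1,2,4a,5,6,7,8,8a-octahydronaphthalen-1-yl]ethan-1-one | C[C@H](O)/C=C\C=C/[C@@H](C)[C@@H]2C=C[C@@H]3CCC[C@@H](C)[C@H]3[C@@H]2C(=O)CCl | intermediate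
25 | methylmalonic acid | CC(C(=O)O)C(=O)O | starting material
26 | 2-methyl-3-oxo-3-{[2-(trimethylsilyl)ethyl]sulfanyl}propanoic acid (racemic) | CC(C(=O)O)C(=O)SCC[Si](C)(C)C | intermediate
27 | (2S,3Z,5Z,7R)-7-[(1R,2S,4aS,8R,8aR)-1-(chloroacetyl)-8-methyl-1,2,4a,5,6,7,8,8a-octahydronaphthalen-2-yl]octa-3,5-dien-2-yl 2-methyl-3-oxo-3-{[2-(trimethylsilyl)ethyl]sulfanyl}propanoate (C2 epimers) | C[C@H](OC(=O)C(C)C(=O)SCC[Si](C)(C)C)/C=C\C=C/[C@@H](C)[C@@H]2C=C[C@@H]3CCC[C@@H](C)[C@H]3[C@@H]2C(=O)CCl | intermediate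
28 | tetrabutylammonium thiocarboxylate of 27 (silylethyl group removed) | CCCC[N+](CCCC)(CCCC)CCCC.C[C@H](OC(=O)C(C)C(=O)[S-])/C=C\C=C/[C@@H](C)[C@@H]2C=C[C@@H]3CCC[C@@H](C)[C@H]3[C@@H]2C(=O)CCl | intermediate
29 | 15-membered thia-lactone, sulfur between C3 and C4 of the macrolide ring (C2 epimers) | CC1C(=O)O[C@@H](C)/C=C\C=C/[C@@H](C)[C@@H]2C=C[C@@H]3CCC[C@@H](C)[C@H]3[C@@H]2C(=O)CSC1=O | intermediate
30 | (2S,6R,7R,8R,12S,15S,16R,17Z,19Z,21S)-4-deschloro macrolide, 14-membered 3,5-diketo lactone (drawn as diketone, enolised in solution) | C[C@@H]1C(=O)O[C@@H](C)/C=C\C=C/[C@@H](C)[C@@H]2C=C[C@@H]3CCC[C@@H](C)[C@H]3[C@@H]2C(=O)CC1=O | intermediate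
31 | CNP0477386.1, (2S,6R,7R,8R,12S,15S,16R,17Z,19Z,21S)-4-chloro-5-hydroxy enol macrolide | C[C@@H]1C(=O)O[C@@H](C)/C=C\C=C/[C@@H](C)[C@@H]2C=C[C@@H]3CCC[C@@H](C)[C@H]3[C@@H]2/C(O)=C(/Cl)C1=O | target

**Step count**
Total: 16 steps. Longest linear sequence: 13 steps (1–6, 8, 10, 11, 12, 14, 15, 16).

**Three steps most likely to fail**

Step 6 (cycloaddition). The C8 methyl must sit axial in the trans-fused transition state, against an intrinsic bias estimated at 1–2 kcal/mol. Catalyst control of about 2.5 kcal/mol should prevail, but the diastereomer ratio may be modest. The dienyl boronate must also tolerate the cationic copper Lewis acid. Fallback, with a covalently bound controller instead of a catalyst: from aldehyde 7, Horner–Wadsworth–Emmons olefination with the phosphonate carrying (R)-4-benzyl-1,3-oxazolidin-2-one gives the (R)-4-benzyl trienimide F1. Me2AlCl (1.4 equiv), CH2Cl2, −30 °C then gives the endo, trans-fused auxiliary-bearing cycloadduct F2 through the two-point aluminium chelate, which exposes the same Re face of C6. Its diastereomers are separable by crystallisation, and K2CO3/MeOH returns to the route at 10.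

Step 8 (lithiation–borylation). The secondary allylic ring boronate is hindered, so the 1,2-shift may be slow, and the lithiated carbamate may attack the ester. Fallback, with substrate-controlled Matteson homologation instead of a chiral carbenoid: from 10, KHF2 in aqueous MeOH gives the potassium trifluoroborate F3. Me3SiCl and (R,R)-1,2-dicyclohexylethane-1,2-diol give the (R,R)-DICHED boronate F4. LiCHCl2 at −100 °C followed by ZnCl2 gives, by a first 1,2-shift under control of the diol, the (S)-α-chloro boronate F5. MeMgBr at −78 °C to rt displaces chloride by a second 1,2-shift with inversion to give the DICHED analogue of 15, F6. F6 takes the place of 15 in step 10, and the route is rejoined at 22.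

Step 15 (proposed ring contraction). The thiomalonate C2–H is more acidic than C4–H, so the productive C4 enolate is a minor species. Reversible aldol closure of C2 onto the C5 ketone, ketene fragmentation or oligomerisation may compete. Fallback with known chemistry (acetoacetylation, C-methylation and dianion Claisen macrocyclisation, as used for this macrolide family): from 23, diketene with catalytic DMAP in CH2Cl2 gives the acetoacetate F7. MeI and K2CO3 in acetone give the 2-methylacetoacetate F8. LiN(SiMe3)2 (3.2 equiv), THF, −78 to 0 °C at high dilution forms the dianion, whose terminal carbon attacks the methyl ester, and the route is rejoined at 30.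

**Further compounds**
F1 | step 6 | (4R)-4-benzyl-3-[(2E,4R,8E,10E)-4-methyl-11-(Bpin)undeca-2,8,10-trienoyl]-1,3-oxazolidin-2-one | O=C(/C=C/[C@H](C)CCC/C=C/C=C/B1OC(C)(C)C(C)(C)O1)N2[C@H](Cc3ccccc3)COC2=O
F2 | step 6 | (4R)-4-benzyl-3-acyl-1,3-oxazolidin-2-one cycloadduct, ring stereocentres as in 9 | CC1(C)C(C)(C)OB(O1)[C@@H]2C=C[C@@H]3CCC[C@@H](C)[C@H]3[C@@H]2C(=O)N4[C@H](Cc5ccccc5)COC4=O
F3 | step 8 | potassium trifluoroborate corresponding to 10 | [K+].F[B-](F)(F)[C@@H]2C=C[C@@H]3CCC[C@@H](C)[C@H]3[C@@H]2C(=O)OC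
F4 | step 8 | (4R,5R)-4,5-dicyclohexyl-1,3,2-dioxaborolane (DICHED) analogue of 10 | B1(O[C@H](C2CCCCC2)[C@@H](C2CCCCC2)O1)[C@@H]3C=C[C@@H]4CCC[C@@H](C)[C@H]4[C@@H]3C(=O)OC
F5 | step 8 | (S)-α-chloro homologue of F4 (chloro(boryl)methyl group at C15) | B1(O[C@H](C2CCCCC2)[C@@H](C2CCCCC2)O1)[C@H](Cl)[C@@H]3C=C[C@@H]4CCC[C@@H](C)[C@H]4[C@@H]3C(=O)OC
F6 | step 8 | DICHED analogue of 15 (16S boronate) | B1(O[C@H](C2CCCCC2)[C@@H](C2CCCCC2)O1)[C@@H](C)[C@@H]3C=C[C@@H]4CCC[C@@H](C)[C@H]4[C@@H]3C(=O)OC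
F7 | step 15 | 3-oxobutanoate (acetoacetate) ester of 23 at O–C21 | C[C@H](OC(=O)CC(C)=O)/C=C\C=C/[C@@H](C)[C@@H]2C=C[C@@H]3CCC[C@@H](C)[C@H]3[C@@H]2C(=O)OC
F8 | step 15 | 2-methyl-3-oxobutanoate ester of 23 at O–C21 (C2 epimers) | C[C@H](OC(=O)C(C)C(C)=O)/C=C\C=C/[C@@H](C)[C@@H]2C=C[C@@H]3CCC[C@@H](C)[C@H]3[C@@H]2C(=O)OC
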